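The C2–C1′ bond between the pyranone ring C and the chromene-fused ring B is the disconnection on which the route rests. C2 lies β to the C4 carbonyl and bears O1, so it is the electrophilic terminus of a chromone (O1–C2=C3–C4=O); C1′, flanked by the 2′-oxygen, is carried as an arylboronic acid. A rhodium-catalysed asymmetric conjugate arylation joins 7-methoxy-5-(prenyloxy)chromone with the 7-(MOM-oxy)-2,2-dimethylchromen-6-ylboronic acid, forming this bond and the only stereocentre, (2S), in one operation. The 5-O-prenyl group is both protecting group and latent C8 prenyl: a europium-catalysed para-Claisen–Cope shift then moves it to C8 and frees the 5-OH, and MOM removal completes the synthesis.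

Key step: step 7

Assumption: the stereocentre of the target is read as (2S) (O1 > C1′ > C3 > H). The facial sense assigned to the (S)-ligand in step 7 rests on the 2-cyclohexenone model of this catalyst class, and the ligand antipode is equally accessible.

**Step 1**
Reactants: 1 5,7-dihydroxy-4H-chromen-4-one
Product: 2 5-hydroxy-7-methoxy-4H-chromen-4-one
Conditions: MeI (1.1 equiv), K2CO3 (1.2 equiv), acetone, reflux
Reagents that add atoms: iodomethane CI
Why: Williamson etherification in which the free, vinylogously acidic 7-OH should react while the 5-OH, hydrogen-bonded to the C4 carbonyl, stays untouched with one equivalent of electrophile.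

**Step 2**
Reactants: 2 5-hydroxy-7-methoxy-4H-chromen-4-one
Product: 3 7-methoxy-5-[(3-methylbut-2-en-1-yl)oxy]-4H-chromen-4-one
Conditions: prenyl bromide (1.5 equiv), K2CO3 (2 equiv), DMF, 50 °C
Reagents that add atoms: 1-bromo-3-methylbut-2-ene CC(C)=CCBr
Why: Williamson etherification of the chelated 5-OH under more forcing conditions, where the reactive allylic bromide and carbonate base should favour O- over C-alkylation and the chromone ring is stable to anhydrous carbonate.

**Step 3**
Reactants: 4 4-bromobenzene-1,3-diol (4-bromoresorcinol)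
Product: 5 2-bromo-5-[(2-methylbut-3-yn-2-yl)oxy]phenol
Conditions: 3-chloro-3-methylbut-1-yne (1.1 equiv), K2CO3 (1.5 equiv), KI (0.2 equiv), CuI (2 mol%), acetone, 55 °C
Reagents that add atoms: 3-chloro-3-methylbut-1-yne CC(C)(Cl)C#C
Why: copper-assisted propargylic etherification in which the bulky tertiary electrophile should be taken by the less hindered, more nucleophilic phenoxide para to bromine and not by the ortho-bromo phenoxide, with the limiting amount of chloride holding back the bis-ether.

**Step 4**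
Reactants: 5 2-bromo-5-[(2-methylbut-3-yn-2-yl)oxy]phenol
Product: 6 1-bromo-2-(methoxymethoxy)-4-[(2-methylbut-3-yn-2-yl)oxy]benzene
Conditions: MOMCl (1.3 equiv), i-Pr2NEt (1.5 equiv), CH2Cl2, 0 °C to rt
Reagents that add atoms: chloromethyl methyl ether COCCl
Why: standard MOM acetal formation on the remaining phenol, which masks the acidic OH for the organolithium step and adds bulk next to the ring carbon flanked by two oxygens.

**Step 5**
Reactants: 6 1-bromo-2-(methoxymethoxy)-4-[(2-methylbut-3-yn-2-yl)oxy]benzene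
Product: 9 6-bromo-7-(methoxymethoxy)-2,2-dimethyl-2H-chromene, via allenylphenol 7 (not isolated), via ortho-quinone methide 8 (not isolated)
Conditions: PhNEt2, 180 °C
Reagents that add atoms: none
Why: aryl propargyl ether Claisen rearrangement cascade, in which the [3,3] shift should go to the unhindered ortho carbon para to OMOM (not the carbon between the two oxygens), enolisation gives 7, a [1,5]-hydrogen shift gives 8 and oxa-6π electrocyclisation closes the 2,2-dimethylpyran ring.

**Step 6**
Reactants: 9 6-bromo-7-(methoxymethoxy)-2,2-dimethyl-2H-chromene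
Product: 12 [7-(methoxymethoxy)-2,2-dimethyl-2H-chromen-6-yl]boronic acid, via aryllithium 10 (not isolated), via lithium aryltriisopropoxyborate 11 (not isolated)
Conditions: n-BuLi (1.05 equiv), THF, −78 °C; B(Oi-Pr)3 (1.5 equiv), −78 to 0 °C; then 1 M aq HCl to pH 5–6, 0 °C
Reagents that add atoms: triisopropyl borate CC(C)OB(OC(C)C)OC(C)C; water O
Why: bromine–lithium exchange gives an aryllithium stabilised by chelation to the ortho MOM oxygen, which is trapped by the borate and hydrolysed at mild pH so that the MOM acetal and the chromene alkene survive.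

**Step 7**
Reactants: 3 7-methoxy-5-[(3-methylbut-2-en-1-yl)oxy]-4H-chromen-4-one; 12 [7-(methoxymethoxy)-2,2-dimethyl-2H-chromen-6-yl]boronic acid (2.5 equiv)
Product: 13 (2S)-7-methoxy-2-[7-(methoxymethoxy)-2,2-dimethyl-2H-chromen-6-yl]-5-[(3-methylbut-2-en-1-yl)oxy]-2,3-dihydro-4H-chromen-4-one
Conditions: [RhCl(C2H4)2]2 (2.5 mol%), (S)-MeO-F12-BIPHEP (5.5 mol%), KOH (20 mol%), degassed 1,4-dioxane/H2O (10:1), 40 °C
Reagents that add atoms: none
Why: Hayashi–Miyaura reaction (Rh(I)-catalysed asymmetric 1,4-addition of an arylboronic acid to a chromone, an established entry to flavanones): transmetallation of 12 to the hydroxo-rhodium complex gives an aryl–Rh(I) species, the C2=C3 bond of 3 inserts with aryl transfer to C2, and the oxa-π-allyl rhodium enolate is protonated at C3 by water, which regenerates Rh–OH. No ring is closed; the C2–C1′ bond forms intermolecularly on the preformed pyranone ring. The new C2 stereocentre is controlled by the ligand: the (S)-biaryl bisphosphine is expected to expose the Re face of C2 (O1 > C3 > H), the face that corresponds to the one attacked in 2-cyclohexenone by (S)-biaryl bisphosphine–rhodium catalysts, and aryl delivery to it gives (2S). The step needs 1,4- over 1,2-addition and insertion faster than protodeboronation of the electron-rich ortho-alkoxy boronic acid; the C2-unsubstituted chromone is the only conjugate acceptor, the peri 5-O-prenyl group shields the C4 carbonyl and replaces a chelating 5-OH that would bind rhodium, the electron-poor ligand speeds transmetallation and insertion, and 12 is used in excess. The prenyl ether, the chromene alkene and the MOM acetal are not expected to react with aryl–Rh(I) under these mild aqueous conditions, and the low base loading limits retro-oxa-Michael opening of the product.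

**Step 8**
Reactants: 13 (2S)-7-methoxy-2-[7-(methoxymethoxy)-2,2-dimethyl-2H-chromen-6-yl]-5-[(3-methylbut-2-en-1-yl)oxy]-2,3-dihydro-4H-chromen-4-one
Product: 16 (2S)-5-hydroxy-7-methoxy-2-[7-(methoxymethoxy)-2,2-dimethyl-2H-chromen-6-yl]-8-(3-methylbut-2-en-1-yl)-2,3-dihydro-4H-chromen-4-one, via ortho-Claisen dienone 14 (not isolated), via para-dienone 15 (not isolated)
Conditions: Eu(fod)3 (10 mol%), CHCl3, 60 °C
Reagents that add atoms: none
Why: europium(III)-catalysed para-Claisen–Cope rearrangement known for 5-O-prenylflavanones, in which chelation of Eu to C4=O and O5 accelerates the [3,3] shift to C6 (14), a Cope shift carries the allyl unit to C8 as a normal prenyl group (15) and tautomerisation gives the chelated 5-OH phenol, while C2 takes no part and should keep its configuration under these neutral conditions.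

**Step 9**
Reactants: 16 (2S)-5-hydroxy-7-methoxy-2-[7-(methoxymethoxy)-2,2-dimethyl-2H-chromen-6-yl]-8-(3-methylbut-2-en-1-yl)-2,3-dihydro-4H-chromen-4-one
Product: 17 (2S)-5-hydroxy-2-(7-hydroxy-2,2-dimethyl-2H-chromen-6-yl)-7-methoxy-8-(3-methylbut-2-en-1-yl)-2,3-dihydro-4H-chromen-4-one (maackiaflavanone A)
Conditions: ZnBr2 (1 equiv), n-PrSH (2 equiv), CH2Cl2, 0 °C, short reaction time
Reagents that add atoms: none
Why: Lewis acid/soft nucleophile cleavage of the aryl MOM acetal (zinc activates the acetal oxygen, the thiol takes the methoxymethyl carbon), which avoids the protic acid or base that could open the C2–O1 benzylic ether, hydrate the prenyl or chromene alkenes or erode the (2S) centre.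

**Compound list**
1 | 5,7-dihydroxy-4H-chromen-4-one | Oc1cc(O)c2c(c1)OC=CC2=O | starting material
2 | 5-hydroxy-7-methoxy-4H-chromen-4-one | COc1cc(O)c2c(c1)OC=CC2=O | intermediate
3 | 7-methoxy-5-[(3-methylbut-2-en-1-yl)oxy]-4H-chromen-4-one | COc1cc(OCC=C(C)C)c2c(c1)OC=CC2=O | intermediate
4 | 4-bromobenzene-1,3-diol | Oc1ccc(Br)c(O)c1 | starting material
5 | 2-bromo-5-[(2-methylbut-3-yn-2-yl)oxy]phenol | C#CC(C)(C)Oc1ccc(Br)c(O)c1 | intermediate
6 | 1-bromo-2-(methoxymethoxy)-4-[(2-methylbut-3-yn-2-yl)oxy]benzene | C#CC(C)(C)Oc1ccc(Br)c(OCOC)c1 | intermediate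
7 | 4-bromo-5-(methoxymethoxy)-2-(3-methylbuta-1,2-dien-1-yl)phenol | CC(C)=C=Cc1cc(Br)c(OCOC)cc1O | intermediate (not isolated)
8 | (6Z)-4-bromo-3-(methoxymethoxy)-6-(3-methylbut-2-en-1-ylidene)cyclohexa-2,4-dien-1-one | O=C1C=C(OCOC)C(Br)=C/C1=C/C=C(C)C | intermediate (not isolated)
9 | 6-bromo-7-(methoxymethoxy)-2,2-dimethyl-2H-chromene | COCOc1cc2OC(C)(C)C=Cc2cc1Br | intermediate
10 | [7-(methoxymethoxy)-2,2-dimethyl-2H-chromen-6-yl]lithium | [Li]c1cc2C=CC(C)(C)Oc2cc1OCOC | intermediate (not isolated)
11 | lithium triisopropoxy[7-(methoxymethoxy)-2,2-dimethyl-2H-chromen-6-yl]borate | [Li+].CC(C)O[B-](OC(C)C)(OC(C)C)c1cc2C=CC(C)(C)Oc2cc1OCOC | intermediate (not isolated)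
12 | [7-(methoxymethoxy)-2,2-dimethyl-2H-chromen-6-yl]boronic acid | COCOc1cc2OC(C)(C)C=Cc2cc1B(O)O | intermediate
13 | (2S)-7-methoxy-2-[7-(methoxymethoxy)-2,2-dimethyl-2H-chromen-6-yl]-5-[(3-methylbut-2-en-1-yl)oxy]-2,3-dihydro-4H-chromen-4-one | COc1cc(OCC=C(C)C)c2c(c1)O[C@H](c1cc3c(cc1OCOC)OC(C)(C)C=C3)CC2=O | intermediate
14 | (2S)-7-methoxy-2-[7-(methoxymethoxy)-2,2-dimethyl-2H-chromen-6-yl]-6-(2-methylbut-3-en-2-yl)-2,3-dihydro-4H-chromene-4,5(6H)-dione (C6 epimers) | COC1=CC2=C(C(=O)C1C(C)(C)C=C)C(=O)C[C@@H](c1cc3c(cc1OCOC)OC(C)(C)C=C3)O2 | intermediate (not isolated)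
15 | (2S)-7-methoxy-2-[7-(methoxymethoxy)-2,2-dimethyl-2H-chromen-6-yl]-8-(3-methylbut-2-en-1-yl)-2,3-dihydro-4H-chromene-4,5(8H)-dione (C8 epimers) | COC1=CC(=O)C2=C(O[C@H](c3cc4c(cc3OCOC)OC(C)(C)C=C4)CC2=O)C1CC=C(C)C | intermediate (not isolated)
16 | (2S)-5-hydroxy-7-methoxy-2-[7-(methoxymethoxy)-2,2-dimethyl-2H-chromen-6-yl]-8-(3-methylbut-2-en-1-yl)-2,3-dihydro-4H-chromen-4-one | COc1cc(O)c2c(c1CC=C(C)C)O[C@H](c1cc3c(cc1OCOC)OC(C)(C)C=C3)CC2=O | intermediate
17 | (2S)-5-hydroxy-2-(7-hydroxy-2,2-dimethyl-2H-chromen-6-yl)-7-methoxy-8-(3-methylbut-2-en-1-yl)-2,3-dihydro-4H-chromen-4-one (maackiaflavanone A) | COc1cc(O)c2c(c1CC=C(C)C)O[C@H](c1cc3c(cc1O)OC(C)(C)C=C3)CC2=O | target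

**Step count**
Total: 9 steps. Longest linear sequence: 7 steps (4 → 5 → 6 → 9 → 12 → 13 → 16 → 17, steps 3–9).

**Steps most likely to fail**

1. Step 7. Protodeboronation of the electron-rich ortho-alkoxy boronic acid may outrun insertion into the deactivated 5,7-dioxygenated chromone. Facial discrimination may be poor with the ortho-substituted aryl group, and base-induced ring opening of the product may erode the enantiomeric purity. The fallback sets out from 3 and 9 and comes back at 13. Chromone 3 would be activated with TBSOTf in CH2Cl2 as the 4-silyloxybenzopyrylium salt 4-[(tert-butyldimethylsilyl)oxy]-7-methoxy-5-[(3-methylbut-2-en-1-yl)oxy]chromenylium triflate F1. Bromide 9 would be lithiated as in step 6 (aryllithium 10) and transmetallated with MgBr2·OEt2 to [7-(methoxymethoxy)-2,2-dimethyl-2H-chromen-6-yl]magnesium bromide F2. Copper-catalysed addition of this Grignard reagent (CuBr·SMe2 cat., THF, −78 °C) at C2 of the pyrylium ring should give the racemic silyl enol ether tert-butyl({7-methoxy-2-[7-(methoxymethoxy)-2,2-dimethyl-2H-chromen-6-yl]-5-[(3-methylbut-2-en-1-yl)oxy]-2H-chromen-4-yl}oxy)dimethylsilane F3. Desilylation with HF·pyridine would give racemic 7-methoxy-2-[7-(methoxymethoxy)-2,2-dimethyl-2H-chromen-6-yl]-5-[(3-methylbut-2-en-1-yl)oxy]-2,3-dihydro-4H-chromen-4-one F4. Preparative HPLC on a chiral stationary phase would then provide the (2S)-enantiomer 13. The same C2–C1′ bond is formed, but with a far stronger electrophile and a nucleophile that cannot protodeboronate, and the configuration is secured by resolution.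

2. Step 3. Alkylation may occur at the ortho-bromo oxygen or at both oxygens, and a wrong-site cyclisation in step 5 would add to the loss. The fallback sets out from 4 and comes back at 9. Pechmann condensation of 4 with malic acid in concentrated H2SO4 at 100 °C fixes the regiochemistry by C–C bond formation para to one hydroxyl and should give 6-bromo-7-hydroxy-2H-chromen-2-one F5. MOM protection (MOMCl, i-Pr2NEt) would give 6-bromo-7-(methoxymethoxy)-2H-chromen-2-one F6. Double 1,2-addition of MeMgBr (3.5 equiv, THF, 0 °C) to the lactone would open it to 4-bromo-2-[(1Z)-3-hydroxy-3-methylbut-1-en-1-yl]-5-(methoxymethoxy)phenol F7. Cyclodehydration of this diol with catalytic PPTS in CH2Cl2 should close the 2,2-dimethylpyran ring and give 9.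

3. Step 8. The ortho-dienone may tautomerise before the Cope shift and so leave a 6-(1,1-dimethylallyl) isomer, and Lewis acid-assisted ionisation of the C2–O1 bond next to the electron-rich ring B may erode the configuration. The fallback sets out from 3 and comes back at 17. The rearrangement is moved to the chromone, which has no stereocentre: Eu(fod)3 in CHCl3 at 60 °C should convert 3 into 5-hydroxy-7-methoxy-8-(3-methylbut-2-en-1-yl)-4H-chromen-4-one F8. MOM protection of the chelated phenol (NaH, MOMCl, DMF, 0 °C) would give 7-methoxy-5-(methoxymethoxy)-8-(3-methylbut-2-en-1-yl)-4H-chromen-4-one F9. The rhodium-catalysed asymmetric conjugate arylation with 12 under the conditions of step 7 should then give (2S)-7-methoxy-5-(methoxymethoxy)-2-[7-(methoxymethoxy)-2,2-dimethyl-2H-chromen-6-yl]-8-(3-methylbut-2-en-1-yl)-2,3-dihydro-4H-chromen-4-one F10. Cleavage of both MOM groups with ZnBr2/n-PrSH as in step 9 would give 17.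

**Further compounds**
F1 | step 7 | 4-[(tert-butyldimethylsilyl)oxy]-7-methoxy-5-[(3-methylbut-2-en-1-yl)oxy]chromenylium trifluoromethanesulfonate | COc1cc(OCC=C(C)C)c2c(O[Si](C)(C)C(C)(C)C)cc[o+]c2c1.[O-]S(=O)(=O)C(F)(F)F
F2 | step 7 | [7-(methoxymethoxy)-2,2-dimethyl-2H-chromen-6-yl]magnesium bromide | COCOc1cc2OC(C)(C)C=Cc2cc1[Mg]Br
F3 | step 7 | racemic tert-butyl({7-methoxy-2-[7-(methoxymethoxy)-2,2-dimethyl-2H-chromen-6-yl]-5-[(3-methylbut-2-en-1-yl)oxy]-2H-chromen-4-yl}oxy)dimethylsilane | COc1cc(OCC=C(C)C)c2c(c1)OC(c1cc3c(cc1OCOC)OC(C)(C)C=C3)C=C2O[Si](C)(C)C(C)(C)C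
F4 | step 7 | racemic 7-methoxy-2-[7-(methoxymethoxy)-2,2-dimethyl-2H-chromen-6-yl]-5-[(3-methylbut-2-en-1-yl)oxy]-2,3-dihydro-4H-chromen-4-one | COc1cc(OCC=C(C)C)c2c(c1)OC(c1cc3c(cc1OCOC)OC(C)(C)C=C3)CC2=O
F5 | step 3 | 6-bromo-7-hydroxy-2H-chromen-2-one | O=c1ccc2cc(Br)c(O)cc2o1
F6 | step 3 | 6-bromo-7-(methoxymethoxy)-2H-chromen-2-one | COCOc1cc2oc(=O)ccc2cc1Br
F7 | step 3 | 4-bromo-2-[(1Z)-3-hydroxy-3-methylbut-1-en-1-yl]-5-(methoxymethoxy)phenol | COCOc1cc(O)c(/C=C\C(C)(C)O)cc1Br
F8 | step 8 | 5-hydroxy-7-methoxy-8-(3-methylbut-2-en-1-yl)-4H-chromen-4-one | COc1cc(O)c2c(c1CC=C(C)C)OC=CC2=O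
F9 | step 8 | 7-methoxy-5-(methoxymethoxy)-8-(3-methylbut-2-en-1-yl)-4H-chromen-4-one | COc1cc(OCOC)c2c(c1CC=C(C)C)OC=CC2=O
F10 | step 8 | (2S)-7-methoxy-5-(methoxymethoxy)-2-[7-(methoxymethoxy)-2,2-dimethyl-2H-chromen-6-yl]-8-(3-methylbut-2-en-1-yl)-2,3-dihydro-4H-chromen-4-one | COc1cc(OCOC)c2c(c1CC=C(C)C)O[C@H](c1cc3c(cc1OCOC)OC(C)(C)C=C3)CC2=O
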